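Late in the east run D stopped growing: it read 19.0 % at 1.33 h and 18.9 % at 2.00 h, then sank while J kept rising. I started there, since at the top of D making equals using.

| flask | L | X | temperature | remark | time |
|---|---|---|---|---|---|
| east | 0.050 M | 0.12 M | 32 °C | run made earlier |  |
| north | 0.071 M | 0.12 M | 49 °C | run made earlier |  |
| autumn | 0.060 M | 0.120 M |  | at 25 °C throughout | 4.0 h |
| dawn | 0.10 M | 0.120 M |  | at 25 °C until 50 min, from then on at 55 °C | 4.0 h |

east run (percent of the L charged)

| time / h | D / % | J / % |
|---|---|---|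
| 0.250 | 8.6 | 2.0 |
| 0.333 | 10.9 | 1.9 |
| 0.500 | 14.3 | 4.4 |
| 0.833 | 17.8 | 10.5 |
| 1.33 | 19.0 | 18.8 |
| 2.00 | 18.9 | 30.2 |
| 3.00 | 17.6 | 43.2 |

north run (percent of the L charged)

| time / min | D / % | J / % |
|---|---|---|
| 8.00 | 12.2 | 7.2 |
| 15.0 | 15.1 | 15.2 |
| 25.0 | 15.1 | 26.4 |
| 30.0 | 14.7 | 31.0 |
| 40.0 | 12.5 | 38.3 |
| 50.0 | 12.7 | 44.2 |
| 60.0 | 11.6 | 49.4 |

(readings scatter by 0.5 percentage points)

- steps under discussion: D -> G; X + J -> Q; L + X -> D; X <-> E; X + D -> J
- the share counts what is present at the end, not what went on to other products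

- which of the two ends with the higher share of D in all that became D or J or Q ("neither" if they lie within 2 percentage points) (autumn / dawn / neither)
- share of D in all that became D or J or Q, autumn
- share of D in all that became D or J or Q, dawn

L + X -> D and X + D -> J each take one X, so X cancels from the ratio of their rates, and at the top of D that ratio gives L/D = κ, the second rate constant over the first. I left Q, G and E aside and took L as what D and J leave. Averaging the two readings at the top gave κ = 2.98 in east, and the same reading in north gave 4.25. So log10 κ went from 0.474 to 0.628. A straight line in temperature put this selectivity factor κ at 2.58 at 25 °C and 4.81 at 55 °C.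

With X cancelled, the share of D follows from a, the fraction of L left: s = (a^κ − a)/[(1 − κ)(1 − a)]. Autumn looks nearly like east, with the same X and L 0.060 M against 0.050 M, but it is colder than east. East's last reading had a = 39.2 %, where the rule gives 27.4 % and the readings 28.9 %. Autumn has the smaller κ, and as a guess, not a reckoning, I took a = 0.5 for it at 4.0 h, more L left than at east's last reading; there the rule gave 42.1 %.

Dawn charges 1.20 X per L, fewer than the 2 that J takes, so X is the limiting reagent there. Treating dawn as wholly at 55 °C, the balance D + 2J = 1.20 gave a = 34.9 % and s = 13.8 %.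

The forecast named autumn, with 41 % (36 % to 46 %) for autumn and 17 % (11 % to 22 %) for dawn, saying of dawn: “X is limiting”. My figures differ from both of its values but stand inside its ranges.

The flasks gave 43.4 % for autumn and 13.6 % for dawn, so autumn ends higher, as forecast. At 4.0 h autumn still held 49.5 % of its L. Put into the rule with κ = 2.58, that gives 41.6 %.

    D → G (k = 4.70 × 10⁻⁷ s⁻¹, Ea = 97.0 kJ mol⁻¹)
    X + J → Q (k = 2.50 × 10⁻⁵ L mol⁻¹ s⁻¹, Ea = 68.0 kJ mol⁻¹)
    L + X → D (k = 7.40 × 10⁻⁴ L mol⁻¹ s⁻¹, Ea = 61.0 kJ mol⁻¹)
    X ⇌ E (K = 0.430, k = 0.00150 s⁻¹, Ea = 95.0 kJ mol⁻¹, ΔH = −28.0 kJ mol⁻¹)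
    X + D → J (k = 0.00180 L mol⁻¹ s⁻¹, Ea = 78.0 kJ mol⁻¹)
    (constants at 25 °C)

A flask like autumn but with 0.30 M of X ended with a = 16.4 %, for which the same κ gives 11.7 %. The computed share there is 12.6 %.

The runs stem from a simulated flask for substances that don't exist; scatter was added.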